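**Retrosynthetic overview**
- The hydroxyquinone is made last, by Teuber oxidation of a 2-alkyl-4-chloro-5-methylresorcinol freed from its bis-MOM ether.
- The C3'–C4' bond and the 4'S carbinol come from a catalytic asymmetric addition of an (E)-alkenylzinc (from a 2-butynyl arene) to a keto-aldehyde.
- The keto-aldehyde comes from ozonolysis of an allyl ketone, which is made in the key step: Lewis-acid opening of an acyclic (S)-epoxy-diene, 6-ring closure, then a 1,2-H / 1,2-CH3 / 1,2-H shift relay ending in the ketone.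
- The epoxy-diene comes from Negishi allylation, Shi epoxidation, carboalumination–iodination and acetylide alkylation; the arene comes from MOM-protected resorcinol by C–H borylation/methylation, chlorination and ortho-lithiation/propargylation.
- Rings: the cyclohexanone is the only ring built (step 5); the benzene ring is bought and becomes the quinone in step 12.

Assumption: 1,3-bis(methoxymethoxy)benzene, the L-fructose-derived Shi ketone and (+)-MIB are taken as catalogue items.

**Step 1**
Reactants: 1 5-bromo-2-methylpent-2-ene; 2 lithium acetylide–ethylenediamine complex (LiC≡CH·H2NCH2CH2NH2)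
Product: 3 6-methylhept-5-en-1-yne
Conditions: DMSO, 10 → 25 °C
Reagents that add atoms: none
Why: SN2 alkylation of an acetylide on a primary homoallylic bromide; no stereocentre is formed.

**Step 2**
Reactants: 3 6-methylhept-5-en-1-yne
Product: 5 (1E)-1-iodo-2,6-dimethylhepta-1,5-diene, via alkenylalane 4 (not isolated)
Conditions: Me3Al, Cp2ZrCl2 (20 mol%), CH2Cl2, 0 → 23 °C; then I2, THF, −30 → 0 °C
Reagents that add atoms: trimethylaluminium (C[Al](C)C); iodine (II)
Why: Zirconium-catalysed syn-carboalumination (Negishi) puts CH3 on the internal and Al on the terminal alkyne carbon, and iodinolysis with retention gives the E vinyl iodide.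

**Step 3**
Reactants: 5 (1E)-1-iodo-2,6-dimethylhepta-1,5-diene
Product: 6 (3S)-3-[(3E)-4-iodo-3-methylbut-3-en-1-yl]-2,2-dimethyloxirane
Conditions: L-fructose-derived Shi ketone (30 mol%), KHSO5 (as 2KHSO5·KHSO4·K2SO4), K2CO3, Bu4NHSO4, MeCN/CH2(OMe)2/aq. Na2B4O7 buffer, −10 → 0 °C
Reagents that add atoms: potassium peroxymonosulfate ([K+].[O-]S(=O)(=O)OO)
Why: Shi asymmetric epoxidation, in which the chiral dioxirane attacks only the electron-rich trisubstituted alkene (the vinyl iodide is deactivated) through the spiro transition state and sets the 3S centre.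

**Step 4**
Reactants: 6 (3S)-3-[(3E)-4-iodo-3-methylbut-3-en-1-yl]-2,2-dimethyloxirane; 7 3-bromoprop-1-ene (allyl bromide)
Product: 9 (3S)-2,2-dimethyl-3-[(3E)-3-methylhepta-3,6-dien-1-yl]oxirane, via allylzinc bromide 8 (not isolated)
Conditions: 7, Zn dust, LiCl, THF, 0 → 23 °C; then 6, Pd(PPh3)4 (5 mol%), THF, 23 °C
Reagents that add atoms: none
Why: Negishi coupling, in which zerovalent palladium inserts into the C–I bond with retention of the E geometry and the allyl group is transferred from zinc, while the trisubstituted epoxide is inert.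

**Step 5**
Reactants: 9 (3S)-2,2-dimethyl-3-[(3E)-3-methylhepta-3,6-dien-1-yl]oxirane
Product: 10 (2R,3S,4R)-2,3,4-trimethyl-3-(prop-2-en-1-yl)cyclohexan-1-one
Conditions: methylaluminium bis(4-bromo-2,6-di-tert-butylphenoxide) (20 mol%), CH2Cl2, −78 → −20 °C
Reagents that add atoms: none
Why: Proposed new method: the chloride-free, very bulky oxophilic aluminium Lewis acid opens the epoxide at its tertiary carbon with π-participation of the trisubstituted alkene through a chair (O–Al equatorial), and because the zwitterion has no base or nucleophile in reach (the aluminate oxygen is buried between the two aryloxides, which also blocks oxa-bridging) the cation relays by three antiperiplanar suprafacial 1,2-shifts (axial H from C3 to C4, axial CH3 from C2 to C3 creating the quaternary centre, axial H from C1 to C2) and is quenched only by the last one, which forms the C=O, so the single epoxide centre is relayed into the all-cis 2R,3S,4R triad and the catalyst is released; the closest known reaction types are the Lewis-acid epoxy-polyene cyclisation, acid-induced friedo-type hydride/methyl backbone shifts of terpenoid decalins and the Meinwald/semipinacol rearrangement of epoxides, which have not been merged into one catalytic stereospecific step on an acyclic epoxy-diene.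

**Step 6**
Reactants: 10 (2R,3S,4R)-2,3,4-trimethyl-3-(prop-2-en-1-yl)cyclohexan-1-one
Product: 12 2-[(1S,2R,6R)-1,2,6-trimethyl-3-oxocyclohexyl]acetaldehyde, via secondary ozonide 11 (not isolated)
Conditions: O3, CH2Cl2, −78 °C; then PPh3, −78 → 23 °C
Reagents that add atoms: ozone ([O-][O+]=O)
Why: Ozonolysis (Criegee mechanism) with reductive work-up excises the terminal CH2 under neutral conditions that leave the three stereocentres untouched.

**Step 7**
Reactants: 13 1,3-bis(methoxymethoxy)benzene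
Product: 15 1,3-bis(methoxymethoxy)-5-methylbenzene, via pinacol boronate 14 (not isolated)
Conditions: B2pin2 (1.0 equiv), [Ir(OMe)(cod)]2 (1.5 mol%), 4,4'-di-tert-butyl-2,2'-bipyridine (3 mol%), THF, 80 °C; then MeI, Pd2(dba)3 (2.5 mol%), P(o-tol)3, K2CO3, DMF/H2O, 60 °C
Reagents that add atoms: iodomethane (CI)
Why: Sterically controlled iridium-catalysed C–H borylation hits only C5 (the one C–H without an ortho substituent), and Suzuki–Miyaura methylation of the crude boronate installs the methyl group.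

**Step 8**
Reactants: 15 1,3-bis(methoxymethoxy)-5-methylbenzene
Product: 16 2-chloro-1,5-bis(methoxymethoxy)-3-methylbenzene
Conditions: NCS (1.05 equiv), MeCN, 0 → 23 °C
Reagents that add atoms: N-chlorosuccinimide (ClN1C(=O)CCC1=O)
Why: Electrophilic aromatic chlorination goes to the position para to one MOM-oxygen and ortho to the other, which is less hindered than the position flanked by both MOM groups.

**Step 9**
Reactants: 16 2-chloro-1,5-bis(methoxymethoxy)-3-methylbenzene; 17 1-bromobut-2-yne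
Product: 19 2-(but-2-yn-1-yl)-4-chloro-1,3-bis(methoxymethoxy)-5-methylbenzene, via aryllithium 18 (not isolated)
Conditions: n-BuLi, THF, 0 °C; then 17, −78 → 23 °C
Reagents that add atoms: none
Why: Directed ortho-metalation between the two MOM-oxygens (no hydrogen sits ortho to chlorine), then SN2 alkylation of the aryllithium by the primary propargylic bromide.

**Step 10**
Reactants: 19 2-(but-2-yn-1-yl)-4-chloro-1,3-bis(methoxymethoxy)-5-methylbenzene; 12 2-[(1S,2R,6R)-1,2,6-trimethyl-3-oxocyclohexyl]acetaldehyde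
Product: 22 (2R,3S,4R)-3-[(2S,3E)-5-[3-chloro-2,6-bis(methoxymethoxy)-4-methylphenyl]-2-hydroxy-3-methylpent-3-en-1-yl]-2,3,4-trimethylcyclohexan-1-one, via alkenylzirconocene 20 (not isolated), via alkenylzinc 21 (not isolated)
Conditions: Cp2Zr(H)Cl, CH2Cl2, 23 → 40 °C; then Me2Zn, toluene, −65 °C; then (+)-3-exo-morpholinoisoborneol [(+)-MIB, 10 mol%], 12, −30 → 0 °C; aq. NH4Cl
Reagents that add atoms: none
Why: Syn-hydrozirconation puts zirconium on the methyl-bearing alkyne carbon (away from the bulky 2,6-disubstituted benzyl group, after equilibration), zirconium-to-zinc transmetalation follows, and the (+)-MIB–zinc alkoxide delivers the alkenyl group to the Re face of the aldehyde (the ketone does not react), setting the 2S carbinol with the E alkene kept (catalytic asymmetric alkenylzinc addition of the Oppolzer–Wipf type).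

**Step 11**
Reactants: 22 (2R,3S,4R)-3-[(2S,3E)-5-[3-chloro-2,6-bis(methoxymethoxy)-4-methylphenyl]-2-hydroxy-3-methylpent-3-en-1-yl]-2,3,4-trimethylcyclohexan-1-one
Product: 24 (2R,3S,4R)-3-[(2S,3E)-5-(3-chloro-2,6-dihydroxy-4-methylphenyl)-2-hydroxy-3-methylpent-3-en-1-yl]-2,3,4-trimethylcyclohexan-1-one, via tris(trimethylsilyl) ether 23 (not isolated)
Conditions: TMSOTf, 2,2'-bipyridyl, CH2Cl2, 0 → 23 °C; then H2O, 23 °C
Reagents that add atoms: none
Why: Silyl triflate/bipyridyl cleavage of aromatic MOM ethers turns each acetal into an aryl silyl ether and a bipyridinium salt without free acid, and water then removes all silyl groups, so the allylic alcohol is not ionised.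

**Step 12**
Reactants: 24 (2R,3S,4R)-3-[(2S,3E)-5-(3-chloro-2,6-dihydroxy-4-methylphenyl)-2-hydroxy-3-methylpent-3-en-1-yl]-2,3,4-trimethylcyclohexan-1-one
Product: 25 2-chloro-5-hydroxy-3-methyl-6-[(2E,4S)-4-hydroxy-3-methyl-5-[(1S,2R,6R)-1,2,6-trimethyl-3-oxocyclohexyl]pent-2-en-1-yl]cyclohexa-2,5-diene-1,4-dione
Conditions: K2[ON(SO3)2] (2.5 equiv), KH2PO4 buffer, acetone/H2O, 0 → 23 °C
Reagents that add atoms: potassium nitrosodisulfonate ([K+].[K+].[O]N(S(=O)(=O)[O-])S(=O)(=O)[O-])
Why: Teuber oxidation, in which the nitrosodisulfonate radical oxidises the phenol, a second equivalent adds at the only free ring position (para to one hydroxyl), and loss of imidodisulfonate gives the para-quinone with the other hydroxyl kept.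

**Compound list**
1 | 5-bromo-2-methylpent-2-ene | CC(C)=CCCBr | starting material
2 | lithium acetylide–ethylenediamine complex | [Li+].[C-]#C.NCCN | starting material
3 | 6-methylhept-5-en-1-yne | C#CCCC=C(C)C | intermediate
4 | [(1E)-2,6-dimethylhepta-1,5-dien-1-yl]dimethylalumane | C[Al](C)/C=C(\C)CCC=C(C)C | intermediate (not isolated)
5 | (1E)-1-iodo-2,6-dimethylhepta-1,5-diene | I/C=C(\C)CCC=C(C)C | intermediate
6 | (3S)-3-[(3E)-4-iodo-3-methylbut-3-en-1-yl]-2,2-dimethyloxirane | CC1(C)O[C@H]1CC/C(C)=C/I | intermediate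
7 | 3-bromoprop-1-ene (allyl bromide) | C=CCBr | starting material
8 | allylzinc bromide | C=CC[Zn]Br | intermediate (not isolated)
9 | (3S)-2,2-dimethyl-3-[(3E)-3-methylhepta-3,6-dien-1-yl]oxirane | CC1(C)O[C@H]1CC/C(C)=C/CC=C | intermediate
10 | (2R,3S,4R)-2,3,4-trimethyl-3-(prop-2-en-1-yl)cyclohexan-1-one | C=CC[C@@]1(C)[C@H](C)CCC(=O)[C@@H]1C | intermediate
11 | (2R,3S,4R)-2,3,4-trimethyl-3-[(1,2,4-trioxolan-3-yl)methyl]cyclohexan-1-one | C1(C[C@@]2(C)[C@H](C)CCC(=O)[C@@H]2C)OCOO1 | intermediate (not isolated)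
12 | 2-[(1S,2R,6R)-1,2,6-trimethyl-3-oxocyclohexyl]acetaldehyde | O=CC[C@@]1(C)[C@H](C)CCC(=O)[C@@H]1C | intermediate
13 | 1,3-bis(methoxymethoxy)benzene | COCOc1cccc(OCOC)c1 | starting material
14 | 2-[3,5-bis(methoxymethoxy)phenyl]-4,4,5,5-tetramethyl-1,3,2-dioxaborolane | COCOc1cc(OCOC)cc(c1)B1OC(C)(C)C(C)(C)O1 | intermediate (not isolated)
15 | 1,3-bis(methoxymethoxy)-5-methylbenzene | COCOc1cc(C)cc(OCOC)c1 | intermediate
16 | 2-chloro-1,5-bis(methoxymethoxy)-3-methylbenzene | COCOc1cc(OCOC)c(Cl)c(C)c1 | intermediate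
17 | 1-bromobut-2-yne | CC#CCBr | starting material
18 | [3-chloro-2,6-bis(methoxymethoxy)-4-methylphenyl]lithium | [Li]c1c(OCOC)cc(C)c(Cl)c1OCOC | intermediate (not isolated)
19 | 2-(but-2-yn-1-yl)-4-chloro-1,3-bis(methoxymethoxy)-5-methylbenzene | CC#CCc1c(OCOC)cc(C)c(Cl)c1OCOC | intermediate
20 | chlorobis(cyclopentadienyl){(2E)-4-[3-chloro-2,6-bis(methoxymethoxy)-4-methylphenyl]but-2-en-2-yl}zirconium | C/C(=C\Cc1c(OCOC)cc(C)c(Cl)c1OCOC)[Zr](Cl)(C1C=CC=C1)C1C=CC=C1 | intermediate (not isolated)
21 | {(2E)-4-[3-chloro-2,6-bis(methoxymethoxy)-4-methylphenyl]but-2-en-2-yl}(methyl)zinc | C/C(=C\Cc1c(OCOC)cc(C)c(Cl)c1OCOC)[Zn]C | intermediate (not isolated)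
22 | (2R,3S,4R)-3-[(2S,3E)-5-[3-chloro-2,6-bis(methoxymethoxy)-4-methylphenyl]-2-hydroxy-3-methylpent-3-en-1-yl]-2,3,4-trimethylcyclohexan-1-one | COCOc1cc(C)c(Cl)c(OCOC)c1C/C=C(\C)[C@@H](O)C[C@@]1(C)[C@H](C)CCC(=O)[C@@H]1C | intermediate
23 | (2R,3S,4R)-3-[(2S,3E)-5-{3-chloro-4-methyl-2,6-bis[(trimethylsilyl)oxy]phenyl}-3-methyl-2-[(trimethylsilyl)oxy]pent-3-en-1-yl]-2,3,4-trimethylcyclohexan-1-one | Cc1cc(O[Si](C)(C)C)c(C/C=C(\C)[C@@H](O[Si](C)(C)C)C[C@@]2(C)[C@H](C)CCC(=O)[C@@H]2C)c(O[Si](C)(C)C)c1Cl | intermediate (not isolated)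
24 | (2R,3S,4R)-3-[(2S,3E)-5-(3-chloro-2,6-dihydroxy-4-methylphenyl)-2-hydroxy-3-methylpent-3-en-1-yl]-2,3,4-trimethylcyclohexan-1-one | Cc1cc(O)c(C/C=C(\C)[C@@H](O)C[C@@]2(C)[C@H](C)CCC(=O)[C@@H]2C)c(O)c1Cl | intermediate
25 | 2-chloro-5-hydroxy-3-methyl-6-[(2E,4S)-4-hydroxy-3-methyl-5-[(1S,2R,6R)-1,2,6-trimethyl-3-oxocyclohexyl]pent-2-en-1-yl]cyclohexa-2,5-diene-1,4-dione | CC1=C(Cl)C(=O)C(C/C=C(\C)[C@@H](O)C[C@@]2(C)[C@H](C)CCC(=O)[C@@H]2C)=C(O)C1=O | target

**Total step count:** 12.
**Longest linear sequence:** 9 steps (steps 1–6, then 10–12).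

**The three steps most likely to fail**

Step 5 (the proposed cascade). The cation may leave the relay early: direct Meinwald hydride shift to an isopropyl ketone before ring closure, proton loss to cyclohexenols, or capture by oxygen to a 7-oxabicyclo[2.2.1]heptane. The fallback uses known chemistry only, sets out from allyl bromide 7 and comes back at ketone 10. Propanal and methyl vinyl ketone are joined by the known diarylprolinol-silyl-ether-catalysed Michael addition to (2R)-2-methyl-5-oxohexanal F1, which is closed by aldol condensation to (4R)-4-methylcyclohex-2-en-1-one F2. Me2CuLi/TMSCl adds anti to the methyl group to give trimethyl{[(3S,4R)-3,4-dimethylcyclohex-1-en-1-yl]oxy}silane F3, and Saegusa–Ito oxidation with Pd(OAc)2 gives (4R)-3,4-dimethylcyclohex-2-en-1-one F4. Allyl bromide 7 is turned with magnesium into allylmagnesium bromide F5, which as its copper reagent (CuBr·SMe2, LiCl) with TMSCl adds to F4 anti to the C4 methyl group and gives the silyl enol ether trimethyl{[(3S,4R)-3,4-dimethyl-3-(prop-2-en-1-yl)cyclohex-1-en-1-yl]oxy}silane F6 with the quaternary centre in place. MeLi frees the lithium enolate F7 regiospecifically, MeI methylates C2, and NaOMe/MeOH equilibration leaves the equatorial 2R methyl group, which is ketone 10.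

Step 10 (alkenylzinc addition). Hydrozirconation may give a regioisomer mixture, the trisubstituted alkenylzinc may add slowly, and the ligand may give poor selectivity with this aliphatic aldehyde. The fallback sets out from alkyne 19 and aldehyde 12 and comes back at 22. Zirconocene 20, made as in step 10, is quenched with iodine to 4-chloro-2-[(2E)-3-iodobut-2-en-1-yl]-1,3-bis(methoxymethoxy)-5-methylbenzene F8, which is purified free of any regioisomer. A Nozaki–Hiyama–Kishi coupling (CrCl2, NiCl2 as catalyst, chiral oxazoline-sulfonamide ligand, Et3N, THF) turns F8 into the alkenylchromium dichloride F9, which adds only to the aldehyde of 12 and gives 22 with the carbinol configuration set by the ligand.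

Step 11 (MOM removal next to the allylic alcohol). Ionisation of the allylic alcohol or ring closure of a phenol onto the side chain would destroy the material. The fallback changes the protecting-group plan, sets out from alkyne 19 and comes back at resorcinol 24. The MOM groups are removed at the robust alkyne stage with HCl/MeOH to give 2-(but-2-yn-1-yl)-4-chloro-5-methylbenzene-1,3-diol F10, which is silylated (TBSCl, imidazole) to 2-(but-2-yn-1-yl)-1,3-bis[(tert-butyldimethylsilyl)oxy]-4-chloro-5-methylbenzene F11. F11 is taken through the step-10 protocol with 12, by way of its alkenylzirconocene F12 and alkenylzinc F13, to the bis-silyl allylic alcohol F14. Buffered TBAF/AcOH at 0 °C under argon then frees both phenols and gives 24.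

**Further compounds**
F1 | step 5 | (2R)-2-methyl-5-oxohexanal | O=C[C@H](C)CCC(C)=O
F2 | step 5 | (4R)-4-methylcyclohex-2-en-1-one | O=C1C=C[C@H](C)CC1
F3 | step 5 | trimethyl{[(3S,4R)-3,4-dimethylcyclohex-1-en-1-yl]oxy}silane | C[C@@H]1C=C(O[Si](C)(C)C)CC[C@H]1C
F4 | step 5 | (4R)-3,4-dimethylcyclohex-2-en-1-one | O=C1C=C(C)[C@H](C)CC1
F5 | step 5 | allylmagnesium bromide | C=CC[Mg]Br
F6 | step 5 | trimethyl{[(3S,4R)-3,4-dimethyl-3-(prop-2-en-1-yl)cyclohex-1-en-1-yl]oxy}silane | C=CC[C@@]1(C)[C@H](C)CCC(O[Si](C)(C)C)=C1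
F7 | step 5 | lithium (3S,4R)-3,4-dimethyl-3-(prop-2-en-1-yl)cyclohex-1-en-1-olate | C=CC[C@@]1(C)[C@H](C)CCC(O[Li])=C1
F8 | step 10 | 4-chloro-2-[(2E)-3-iodobut-2-en-1-yl]-1,3-bis(methoxymethoxy)-5-methylbenzene | C/C(I)=C\Cc1c(OCOC)cc(C)c(Cl)c1OCOC
F9 | step 10 | dichloro{(2E)-4-[3-chloro-2,6-bis(methoxymethoxy)-4-methylphenyl]but-2-en-2-yl}chromium | C/C(=C\Cc1c(OCOC)cc(C)c(Cl)c1OCOC)[Cr](Cl)Cl
F10 | step 11 | 2-(but-2-yn-1-yl)-4-chloro-5-methylbenzene-1,3-diol | CC#CCc1c(O)cc(C)c(Cl)c1O
F11 | step 11 | 2-(but-2-yn-1-yl)-1,3-bis[(tert-butyldimethylsilyl)oxy]-4-chloro-5-methylbenzene | CC#CCc1c(O[Si](C)(C)C(C)(C)C)cc(C)c(Cl)c1O[Si](C)(C)C(C)(C)C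
F12 | step 11 | chlorobis(cyclopentadienyl){(2E)-4-{2,6-bis[(tert-butyldimethylsilyl)oxy]-3-chloro-4-methylphenyl}but-2-en-2-yl}zirconium | C/C(=C\Cc1c(O[Si](C)(C)C(C)(C)C)cc(C)c(Cl)c1O[Si](C)(C)C(C)(C)C)[Zr](Cl)(C1C=CC=C1)C1C=CC=C1
F13 | step 11 | {(2E)-4-{2,6-bis[(tert-butyldimethylsilyl)oxy]-3-chloro-4-methylphenyl}but-2-en-2-yl}(methyl)zinc | C/C(=C\Cc1c(O[Si](C)(C)C(C)(C)C)cc(C)c(Cl)c1O[Si](C)(C)C(C)(C)C)[Zn]C
F14 | step 11 | (2R,3S,4R)-3-[(2S,3E)-5-{2,6-bis[(tert-butyldimethylsilyl)oxy]-3-chloro-4-methylphenyl}-2-hydroxy-3-methylpent-3-en-1-yl]-2,3,4-trimethylcyclohexan-1-one | Cc1cc(O[Si](C)(C)C(C)(C)C)c(C/C=C(\C)[C@@H](O)C[C@@]2(C)[C@H](C)CCC(=O)[C@@H]2C)c(O[Si](C)(C)C(C)(C)C)c1Cl
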